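**Strategy**

Everything rests on C4 of the third flavan unit: a diarylmethine carbon next to C3–OH, bonded to C4a of its own ring A and to C6 of the bottom epicatechin, hence an aldehyde carbon in disguise. The unit is therefore built de novo. An α-hydroxy aldehyde, tethered through the O1–C2 aryl ether to a bromine-capped phloroglucinol ring that already carries the top dimer, undergoes Friedel–Crafts ring closure C4a→C4 (ring C); the resulting flavan-3,4-diol ionises in the same flask and its C4 cation is captured by C6 of 8-bromo-epicatechin. One operation thus closes the ring, forges the last interflavan bond and sets C4.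

Key step: step 16

Remark on naming: the four flavan units are called top (epicatechin), second (epiafzelechin), third (epicatechin, built de novo) and bottom (epicatechin); ring A is the benzo ring, ring C the pyran ring, ring B the pendant aryl ring.
Assumption: (−)-epiafzelechin (6) is taken as a purchasable natural flavan-3-ol, like (−)-epicatechin.

**Route**

Step 1
Reactants: 1 (−)-epicatechin
Product: 2 5,7,3',4'-tetra-O-benzyl-(−)-epicatechin
Conditions: BnBr (4.5 equiv), K2CO3, DMF, 0 °C to rt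
Reagents that add atoms: benzyl bromide, BrCc1ccccc1
Why: Williamson ether synthesis in which K2CO3 deprotonates only the four phenols, so the secondary 3-OH stays free and no stereocentre is touched.

Step 2
Reactants: 2 5,7,3',4'-tetra-O-benzyl-(−)-epicatechin
Product: 3 8-bromo-5,7,3',4'-tetra-O-benzyl-(−)-epicatechin
Conditions: NBS (1.0 equiv), CH2Cl2, −78 °C to rt
Reagents that add atoms: N-bromosuccinimide, O=C1CCC(=O)N1Br
Why: Electrophilic aromatic bromination at C8, the most reactive ring A carbon of benzylated flavan-3-ols (flanked by the ring oxygen and one benzyloxy group); the bromine later forces this unit to react through C6.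

Step 3
Reactants: 2 5,7,3',4'-tetra-O-benzyl-(−)-epicatechin
Product: 4 5,7,3',4'-tetra-O-benzyl-4β-(2-ethoxyethoxy)-(−)-epicatechin
Conditions: DDQ (2 equiv), 2-ethoxyethanol (10 equiv), CH2Cl2, rt
Reagents that add atoms: 2-ethoxyethanol, CCOCCO
Why: DDQ benzylic oxidation, in which hydride abstraction at C4 gives the ring-A-stabilised flavan-4-yl cation that the alcohol captures anti to the 3-OH, setting the 4β (3,4-trans) ether.

Step 4
Reactants: 4 5,7,3',4'-tetra-O-benzyl-4β-(2-ethoxyethoxy)-(−)-epicatechin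
Product: 5 6,8-dibromo-5,7,3',4'-tetra-O-benzyl-4β-(2-ethoxyethoxy)-(−)-epicatechin
Conditions: NBS (2.1 equiv), CH2Cl2, 0 °C to rt
Reagents that add atoms: N-bromosuccinimide, O=C1CCC(=O)N1Br
Why: Electrophilic aromatic bromination of both remaining ring A carbons removes every nucleophilic site from the future electrophile, so that it cannot self-condense.

Step 5
Reactants: 6 (−)-epiafzelechin
Product: 7 5,7,4'-tri-O-benzyl-(−)-epiafzelechin
Conditions: BnBr (3.3 equiv), K2CO3, DMF, 0 °C to rt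
Reagents that add atoms: benzyl bromide, BrCc1ccccc1
Why: Williamson ether synthesis of the three phenols only, as in step 1.

Step 6
Reactants: 7 5,7,4'-tri-O-benzyl-(−)-epiafzelechin
Product: 8 5,7,4'-tri-O-benzyl-4β-(2-ethoxyethoxy)-(−)-epiafzelechin
Conditions: DDQ (2 equiv), 2-ethoxyethanol (10 equiv), CH2Cl2, rt
Reagents that add atoms: 2-ethoxyethanol, CCOCCO
Why: DDQ benzylic oxidation at C4 with capture of the cation by the alcohol anti to the 3-OH (4β ether), as in step 3.

Step 7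
Reactants: 8 5,7,4'-tri-O-benzyl-4β-(2-ethoxyethoxy)-(−)-epiafzelechin
Product: 9 8-bromo-5,7,4'-tri-O-benzyl-4β-(2-ethoxyethoxy)-(−)-epiafzelechin
Conditions: NBS (1.0 equiv), CH2Cl2, −78 °C to rt
Reagents that add atoms: N-bromosuccinimide, O=C1CCC(=O)N1Br
Why: Electrophilic aromatic bromination at C8 as in step 2, leaving C6 as the only free ring A carbon of the second unit.

Step 8
Reactants: 9 8-bromo-5,7,4'-tri-O-benzyl-4β-(2-ethoxyethoxy)-(−)-epiafzelechin
Product: 10 8-bromo-5,7,4'-tri-O-benzyl-4β-[(2,6-dimethylphenyl)sulfanyl]-(−)-epiafzelechin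
Conditions: 2,6-dimethylbenzenethiol (3 equiv), BF3·OEt2 (0.3 equiv), CH2Cl2, −78 to −40 °C
Reagents that add atoms: 2,6-dimethylbenzenethiol, Cc1cccc(C)c1S
Why: Lewis-acid-mediated SN1 exchange (thiolysis) at C4, the thiol attacking the flavan-4-yl cation anti to the 3-OH to give the 4β-thioether, a latent leaving group that is inert to hard Lewis acids but ionised by silver salts.

Step 9
Reactants: 5 6,8-dibromo-5,7,3',4'-tetra-O-benzyl-4β-(2-ethoxyethoxy)-(−)-epicatechin; 10 8-bromo-5,7,4'-tri-O-benzyl-4β-[(2,6-dimethylphenyl)sulfanyl]-(−)-epiafzelechin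
Product: 11 top dimer thioether (top unit C4 bonded 4β to C6 of the second unit)
Conditions: 5 (1.3 equiv), BF3·OEt2 (0.5 equiv), 4 Å MS, CH2Cl2, −78 to −30 °C
Reagents that add atoms: none
Why: Lewis-acid-promoted Friedel–Crafts interflavan coupling (SN1) in which the C4 cation from 5 attacks C6, the only unsubstituted ring A carbon of 10, anti to its own 3-OH, setting the 4β centre of the top unit while the thioether survives.

Step 10
Reactants: 12 3,5-bis(benzyloxy)phenol
Product: 13 4-bromo-3,5-bis(benzyloxy)phenol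
Conditions: NBS (1.0 equiv), DMF, −20 °C
Reagents that add atoms: N-bromosuccinimide, O=C1CCC(=O)N1Br
Why: Electrophilic aromatic bromination under a para-selective protocol for phenols (NBS in DMF), so the carbon para to the free OH should be brominated, any 2-bromo isomer being removed by chromatography; the bromine later blocks C6 of the third unit.

Step 11
Reactants: 14 4-bromo-1,2-bis(benzyloxy)benzene; 15 (R)-2,2-dimethyl-1,3-dioxolane-4-carbaldehyde
Product: 16 (S)-[3,4-bis(benzyloxy)phenyl][(4R)-2,2-dimethyl-1,3-dioxolan-4-yl]methanol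
Conditions: 14, Mg turnings, THF, 50 °C; then 15, −78 °C; H2O work-up
Reagents that add atoms: none
Why: Grignard addition under Felkin–Anh control, the aryl nucleophile adding anti to the dioxolane C–O bond so that the new carbinol centre is S (anti adduct); the minor syn epimer is removed by chromatography.

Step 12
Reactants: 16 (S)-[3,4-bis(benzyloxy)phenyl][(4R)-2,2-dimethyl-1,3-dioxolan-4-yl]methanol; 13 4-bromo-3,5-bis(benzyloxy)phenol
Product: 17 (4R)-4-{(R)-[3,4-bis(benzyloxy)phenyl][4-bromo-3,5-bis(benzyloxy)phenoxy]methyl}-2,2-dimethyl-1,3-dioxolane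
Conditions: PPh3 (1.5 equiv), DIAD (1.5 equiv), toluene, 0 °C to rt
Reagents that add atoms: none
Why: Mitsunobu etherification, the phenol displacing the activated benzylic alcohol by SN2 with inversion, which turns the anti alcohol into the syn aryl ether and sets C2 of the third unit as R.

Step 13
Reactants: 11 top dimer thioether; 17 aryl ether acetonide
Product: 18 dimer–aryl ether acetonide (C4 of the second unit bonded 4β to the phenoxy ring carbon ortho to the ether oxygen)
Conditions: 17 (1.5 equiv), AgBF4 (1.5 equiv), 2,6-di-tert-butyl-4-methylpyridine (2 equiv), 4 Å MS, CH2Cl2, −40 to 0 °C, dark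
Reagents that add atoms: none
Why: Thiophilic activation by AgBF4 removes the thioether as silver thiolate and the resulting flavan-4-yl cation alkylates 17 (Friedel–Crafts) at one of its two equivalent carbons ortho to the ether oxygen, the para carbon being blocked by bromine, with attack anti to the 3-OH setting the 4β centre of the second unit.

Step 14
Reactants: 18 dimer–aryl ether acetonide
Product: 19 dimer–aryl ether (2R,3R)-propane-1,2-diol
Conditions: AcOH/H2O/THF (3:1:1), 45 °C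
Reagents that add atoms: none
Why: Acid-catalysed acetal hydrolysis of the terminal isopropylidene group under conditions too mild to ionise the benzylic ethers or the interflavan bonds.

Step 15
Reactants: 19 dimer–aryl ether (2R,3R)-propane-1,2-diol
Product: 20 dimer–aryl ether (2S,3R)-2-hydroxypropanal
Conditions: TEMPO (0.2 equiv), PhI(OAc)2 (1.1 equiv), CH2Cl2, rt; used crude
Reagents that add atoms: none
Why: TEMPO/PhI(OAc)2 oxidation, the oxoammonium salt oxidising the primary alcohol selectively in the presence of the secondary alcohols, with only 1.1 equiv of oxidant to avoid glycol cleavage.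

Step 16
Reactants: 20 dimer–aryl ether (2S,3R)-2-hydroxypropanal; 3 8-bromo-5,7,3',4'-tetra-O-benzyl-(−)-epicatechin
Product: 23 protected tetramer (pentadeca-O-benzyl pentabromo tetramer), via flavan-3,4-diol 21 (not isolated), via flavan-4-yl cation 22 (not isolated)
Conditions: 3 (3 equiv), BF3·OEt2 (0.5 equiv), 4 Å MS, CH2Cl2, −78 to −20 °C
Reagents that add atoms: none
Why: BF3·OEt2 activates the aldehyde of 20, and the only free CH of the phloroglucinol-type ring (ortho to the ether oxygen, para to a benzyloxy group) attacks C4 in a 6-exo-trig intramolecular Friedel–Crafts hydroxyalkylation that closes ring C of the third unit through the C4–C4a bond and gives flavan-3,4-diol 21. The Lewis acid then ionises the doubly activated benzylic C4–OH of 21 to the flavan-4-yl cation 22, which is intercepted by C6 of 3 in a second, intermolecular Friedel–Crafts alkylation. The closest known reaction types are the acid-mediated cyclisation of 3-aryloxypropanals to chroman-4-ols and the Lewis-acid-promoted condensation of C4-oxygenated flavan-3-ols (leucoanthocyanidin type) with flavan nucleophiles. The C4–OH configuration of 21 is irrelevant because it is erased in 22; the final C4 centre is set by approach of 3 anti to the pseudo-axial C3–OH of the half-chair 2,3-cis cation, which should give the 3,4-trans (4β) bond. Site selectivity is secured by the bromine caps: every ring A carbon of 20 is substituted or brominated except the cyclising one, the catechol rings are far less nucleophilic and would have to close a strained five-membered ring, and C8–Br of 3 leaves C6 as its only reactive carbon. Should 3 add to the aldehyde first, the resulting carbinol ionises to a cation stabilised by the bottom unit and closes the same C4–C4a bond, so both orders converge on 23.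

Step 17
Reactants: 23 protected tetramer
Product: 24 epicatechin-(4β→6)-epiafzelechin-(4β→8)-epicatechin-(4β→6)-epicatechin (target)
Conditions: H2 (1 atm), Pd(OH)2/C, Et3N (6 equiv), THF/MeOH/H2O, rt
Reagents that add atoms: none
Why: Catalytic hydrogenolysis cleaves the fifteen benzyl ethers and hydrodebrominates the five aryl bromides in one operation, Et3N trapping the HBr so that the acid-labile interflavan bonds survive.

**Compound list**

1 | (−)-epicatechin, (2R,3R)-2-(3,4-dihydroxyphenyl)chromane-3,5,7-triol | O[C@@H]1Cc2c(O)cc(O)cc2O[C@@H]1c1ccc(O)c(O)c1 | starting material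
2 | 5,7,3',4'-tetra-O-benzyl-(−)-epicatechin (2R,3R) | O[C@@H]1Cc2c(OCc3ccccc3)cc(OCc3ccccc3)cc2O[C@@H]1c1ccc(OCc2ccccc2)c(OCc2ccccc2)c1 | intermediate
3 | 8-bromo-5,7,3',4'-tetra-O-benzyl-(−)-epicatechin (2R,3R) | O[C@@H]1Cc2c(OCc3ccccc3)cc(OCc3ccccc3)c(Br)c2O[C@@H]1c1ccc(OCc2ccccc2)c(OCc2ccccc2)c1 | intermediate
4 | 5,7,3',4'-tetra-O-benzyl-4β-(2-ethoxyethoxy)-(−)-epicatechin (2,3-cis, 3,4-trans) | O[C@@H]1[C@@H](OCCOCC)c2c(OCc3ccccc3)cc(OCc3ccccc3)cc2O[C@@H]1c1ccc(OCc2ccccc2)c(OCc2ccccc2)c1 | intermediate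
5 | 6,8-dibromo-5,7,3',4'-tetra-O-benzyl-4β-(2-ethoxyethoxy)-(−)-epicatechin | O[C@@H]1[C@@H](OCCOCC)c2c(OCc3ccccc3)c(Br)c(OCc3ccccc3)c(Br)c2O[C@@H]1c1ccc(OCc2ccccc2)c(OCc2ccccc2)c1 | intermediate
6 | (−)-epiafzelechin, (2R,3R)-2-(4-hydroxyphenyl)chromane-3,5,7-triol | O[C@@H]1Cc2c(O)cc(O)cc2O[C@@H]1c1ccc(O)cc1 | starting material
7 | 5,7,4'-tri-O-benzyl-(−)-epiafzelechin | O[C@@H]1Cc2c(OCc3ccccc3)cc(OCc3ccccc3)cc2O[C@@H]1c1ccc(OCc2ccccc2)cc1 | intermediate
8 | 5,7,4'-tri-O-benzyl-4β-(2-ethoxyethoxy)-(−)-epiafzelechin | O[C@@H]1[C@@H](OCCOCC)c2c(OCc3ccccc3)cc(OCc3ccccc3)cc2O[C@@H]1c1ccc(OCc2ccccc2)cc1 | intermediate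
9 | 8-bromo-5,7,4'-tri-O-benzyl-4β-(2-ethoxyethoxy)-(−)-epiafzelechin | O[C@@H]1[C@@H](OCCOCC)c2c(OCc3ccccc3)cc(OCc3ccccc3)c(Br)c2O[C@@H]1c1ccc(OCc2ccccc2)cc1 | intermediate
10 | 8-bromo-5,7,4'-tri-O-benzyl-4β-[(2,6-dimethylphenyl)sulfanyl]-(−)-epiafzelechin (thioether trans to 3-OH) | O[C@@H]1[C@@H](Sc2c(C)cccc2C)c2c(OCc3ccccc3)cc(OCc3ccccc3)c(Br)c2O[C@@H]1c1ccc(OCc2ccccc2)cc1 | intermediate
11 | top dimer thioether: [6,8-dibromo-5,7,3',4'-tetra-O-benzylepicatechin]-(4β→6)-[8-bromo-5,7,4'-tri-O-benzyl-4β-(2,6-dimethylphenylsulfanyl)epiafzelechin] | c6ccccc6COc1ccc([C@H]2Oc3c(Br)c(OCc6ccccc6)c([C@H]4c5c(OCc6ccccc6)c(Br)c(OCc6ccccc6)c(Br)c5O[C@H](c5ccc(OCc6ccccc6)c(OCc6ccccc6)c5)[C@@H]4O)c(OCc6ccccc6)c3[C@H](Sc3c(C)cccc3C)[C@H]2O)cc1 | intermediate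
12 | 3,5-bis(benzyloxy)phenol | Oc1cc(OCc2ccccc2)cc(OCc2ccccc2)c1 | starting material
13 | 4-bromo-3,5-bis(benzyloxy)phenol | Oc1cc(OCc2ccccc2)c(Br)c(OCc2ccccc2)c1 | intermediate
14 | 4-bromo-1,2-bis(benzyloxy)benzene | Brc1ccc(OCc2ccccc2)c(OCc2ccccc2)c1 | starting material
15 | (R)-2,2-dimethyl-1,3-dioxolane-4-carbaldehyde | O=C[C@H]1COC(C)(C)O1 | starting material
16 | (S)-[3,4-bis(benzyloxy)phenyl][(4R)-2,2-dimethyl-1,3-dioxolan-4-yl]methanol (anti) | O[C@@H](c1ccc(OCc2ccccc2)c(OCc2ccccc2)c1)[C@H]1COC(C)(C)O1 | intermediate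
17 | (4R)-4-{(R)-[3,4-bis(benzyloxy)phenyl][4-bromo-3,5-bis(benzyloxy)phenoxy]methyl}-2,2-dimethyl-1,3-dioxolane (syn ether) | Brc1c(OCc2ccccc2)cc(O[C@H](c2ccc(OCc3ccccc3)c(OCc3ccccc3)c2)[C@H]2COC(C)(C)O2)cc1OCc1ccccc1 | intermediate
18 | dimer–aryl ether acetonide: dimer of 11 in which C4 of the second unit carries, 4β and in place of sulfur, C2 of the phenoxy ring of 17 (the carbon ortho to the ether oxygen) | c6ccccc6COc1ccc([C@H]2Oc3c(Br)c(OCc6ccccc6)c([C@H]4c5c(OCc6ccccc6)c(Br)c(OCc6ccccc6)c(Br)c5O[C@H](c5ccc(OCc6ccccc6)c(OCc6ccccc6)c5)[C@@H]4O)c(OCc6ccccc6)c3[C@H](c3c(OCc6ccccc6)c(Br)c(OCc6ccccc6)cc3O[C@H](c3ccc(OCc6ccccc6)c(OCc6ccccc6)c3)[C@H]3COC(C)(C)O3)[C@H]2O)cc1 | intermediate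
19 | diol from 18: the dioxolane is replaced by a (2R,3R)-3-aryl-3-aryloxypropane-1,2-diol chain | c6ccccc6COc1ccc([C@H]2Oc3c(Br)c(OCc6ccccc6)c([C@H]4c5c(OCc6ccccc6)c(Br)c(OCc6ccccc6)c(Br)c5O[C@H](c5ccc(OCc6ccccc6)c(OCc6ccccc6)c5)[C@@H]4O)c(OCc6ccccc6)c3[C@H](c3c(OCc6ccccc6)c(Br)c(OCc6ccccc6)cc3O[C@H](c3ccc(OCc6ccccc6)c(OCc6ccccc6)c3)[C@H](O)CO)[C@H]2O)cc1 | intermediate
20 | aldehyde from 19: (2S,3R)-3-aryl-3-aryloxy-2-hydroxypropanal chain | c6ccccc6COc1ccc([C@H]2Oc3c(Br)c(OCc6ccccc6)c([C@H]4c5c(OCc6ccccc6)c(Br)c(OCc6ccccc6)c(Br)c5O[C@H](c5ccc(OCc6ccccc6)c(OCc6ccccc6)c5)[C@@H]4O)c(OCc6ccccc6)c3[C@H](c3c(OCc6ccccc6)c(Br)c(OCc6ccccc6)cc3O[C@H](c3ccc(OCc6ccccc6)c(OCc6ccccc6)c3)[C@H](O)C=O)[C@H]2O)cc1 | intermediate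
21 | trimeric flavan-3,4-diol: third unit ring C closed, 6-bromo-5,7,3',4'-tetra-O-benzyl, (2R,3R), C4–OH as a mixture of epimers | c6ccccc6COc1ccc([C@H]2Oc3c(Br)c(OCc6ccccc6)c([C@H]4c5c(OCc6ccccc6)c(Br)c(OCc6ccccc6)c(Br)c5O[C@H](c5ccc(OCc6ccccc6)c(OCc6ccccc6)c5)[C@@H]4O)c(OCc6ccccc6)c3[C@H](c3c(OCc6ccccc6)c(Br)c(OCc6ccccc6)c4c3O[C@H](c3ccc(OCc6ccccc6)c(OCc6ccccc6)c3)[C@H](O)C4O)[C@H]2O)cc1 | intermediate (not isolated)
22 | flavan-4-yl cation of the third unit derived from 21 | c6ccccc6COc1ccc([C@H]2Oc3c(Br)c(OCc6ccccc6)c([C@H]4c5c(OCc6ccccc6)c(Br)c(OCc6ccccc6)c(Br)c5O[C@H](c5ccc(OCc6ccccc6)c(OCc6ccccc6)c5)[C@@H]4O)c(OCc6ccccc6)c3[C@H](c3c(OCc6ccccc6)c(Br)c(OCc6ccccc6)c4c3O[C@H](c3ccc(OCc6ccccc6)c(OCc6ccccc6)c3)[C@H](O)[CH+]4)[C@H]2O)cc1 | intermediate (not isolated)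
23 | protected tetramer: [6,8-dibromo-5,7,3',4'-tetra-O-benzylepicatechin]-(4β→6)-[8-bromo-5,7,4'-tri-O-benzylepiafzelechin]-(4β→8)-[6-bromo-5,7,3',4'-tetra-O-benzylepicatechin]-(4β→6)-[8-bromo-5,7,3',4'-tetra-O-benzylepicatechin] | c6ccccc6COc1ccc([C@H]2Oc3c(Br)c(OCc6ccccc6)c([C@H]4c5c(OCc6ccccc6)c(Br)c(OCc6ccccc6)c(Br)c5O[C@H](c5ccc(OCc6ccccc6)c(OCc6ccccc6)c5)[C@@H]4O)c(OCc6ccccc6)c3[C@H](c3c(OCc6ccccc6)c(Br)c(OCc6ccccc6)c4c3O[C@H](c3ccc(OCc6ccccc6)c(OCc6ccccc6)c3)[C@H](O)[C@H]4c3c(OCc6ccccc6)c(Br)c4c(c3OCc6ccccc6)C[C@@H](O)[C@@H](c3ccc(OCc6ccccc6)c(OCc6ccccc6)c3)O4)[C@H]2O)cc1 | intermediate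
24 | epicatechin-(4β→6)-epiafzelechin-(4β→8)-epicatechin-(4β→6)-epicatechin (all units 2R,3R; all interflavan bonds 3,4-trans) | Oc1ccc([C@H]2Oc3cc(O)c([C@H]4c5c(O)cc(O)cc5O[C@H](c5ccc(O)c(O)c5)[C@@H]4O)c(O)c3[C@H](c3c(O)cc(O)c4c3O[C@H](c3ccc(O)c(O)c3)[C@H](O)[C@H]4c3c(O)cc4c(c3O)C[C@@H](O)[C@@H](c3ccc(O)c(O)c3)O4)[C@H]2O)cc1 | target

**Count**

Total steps: 17. Longest linear sequence: 10 steps (6 → 7 → 8 → 9 → 10 → 11 → 18 → 19 → 20 → 23 → 24, steps 5, 6, 7, 8, 9, 13, 14, 15, 16, 17).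

**Three steps most likely to fail, with fallbacks**

Step 16 (key cascade). What may go wrong: the cation formed from the flavan-3,4-diol is captured too slowly by the bromine-deactivated nucleophile and is lost by proton loss or hydration, or the unprotected α-hydroxy aldehyde degrades before ring closure is complete. Fallback: the cascade is split into two separately optimisable operations through an isolable compound. Setting out from aldehyde 20, the ring closure is run with catalytic BF3·OEt2 in CH2Cl2 containing an excess of 2-ethoxyethanol at −40 °C. The same Friedel–Crafts closure of the C4–C4a bond is then followed by capture of the cation by the alcohol, which should give the stable trimeric 4β-(2-ethoxyethoxy) ether F1. This ether is condensed with 3 under TMSOTf in CH2Cl2 at −78 °C, the classical coupling of a C4-alkoxy flavan, and the route is rejoined at 23.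

Step 13 (silver-mediated coupling). What may go wrong: Friedel–Crafts attack of the bromine-deactivated, doubly flanked open-chain aryl carbon on the hindered dimer cation is slow, so that the cation eliminates or the acetonide is lost. Fallback: ring closure is moved in front of the coupling. Setting out from 17, the acetonide is hydrolysed with aqueous AcOH to the monomeric diol F2, which is oxidised with TEMPO and PhI(OAc)2 to the monomeric α-hydroxy aldehyde F3. BF3·OEt2 with 2-ethoxyethanol then closes ring C to the monomeric 6-bromo flavan C4 ether F4, whose only free ring A carbon is the unhindered and more nucleophilic C8. AgBF4-mediated coupling of 11 with F4 gives the trimeric ether F1, and TMSOTf-promoted condensation with 3 returns to the route at 23.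

Step 11 (Grignard addition). What may go wrong: poor facial selectivity, Felkin–Anh and chelation-controlled addition competing, so that much of the syn epimer forms. Fallback: setting out from 16 as its epimer mixture, Dess–Martin oxidation gives the aryl ketone F5. Chelation-controlled reduction with Zn(BH4)2 in Et2O at −30 °C should then deliver the anti alcohol selectively, coming back to the route at 16.

**Further compounds**

F1 | step 16 | trimeric C4 ether: [6,8-dibromo-5,7,3',4'-tetra-O-benzylepicatechin]-(4β→6)-[8-bromo-5,7,4'-tri-O-benzylepiafzelechin]-(4β→8)-[6-bromo-5,7,3',4'-tetra-O-benzyl-4β-(2-ethoxyethoxy)epicatechin] | c6ccccc6COc1ccc([C@H]2Oc3c(Br)c(OCc6ccccc6)c([C@H]4c5c(OCc6ccccc6)c(Br)c(OCc6ccccc6)c(Br)c5O[C@H](c5ccc(OCc6ccccc6)c(OCc6ccccc6)c5)[C@@H]4O)c(OCc6ccccc6)c3[C@H](c3c(OCc6ccccc6)c(Br)c(OCc6ccccc6)c4c3O[C@H](c3ccc(OCc6ccccc6)c(OCc6ccccc6)c3)[C@H](O)[C@H]4OCCOCC)[C@H]2O)cc1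
F2 | step 13 | (2R,3R)-3-[3,4-bis(benzyloxy)phenyl]-3-[4-bromo-3,5-bis(benzyloxy)phenoxy]propane-1,2-diol | Brc1c(OCc2ccccc2)cc(O[C@H](c2ccc(OCc3ccccc3)c(OCc3ccccc3)c2)[C@H](O)CO)cc1OCc1ccccc1
F3 | step 13 | (2S,3R)-3-[3,4-bis(benzyloxy)phenyl]-3-[4-bromo-3,5-bis(benzyloxy)phenoxy]-2-hydroxypropanal | Brc1c(OCc2ccccc2)cc(O[C@H](c2ccc(OCc3ccccc3)c(OCc3ccccc3)c2)[C@H](O)C=O)cc1OCc1ccccc1
F4 | step 13 | 6-bromo-5,7,3',4'-tetra-O-benzyl-4β-(2-ethoxyethoxy)-(−)-epicatechin | O[C@@H]1[C@@H](OCCOCC)c2c(OCc3ccccc3)c(Br)c(OCc3ccccc3)cc2O[C@@H]1c1ccc(OCc2ccccc2)c(OCc2ccccc2)c1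
F5 | step 11 | [3,4-bis(benzyloxy)phenyl][(4R)-2,2-dimethyl-1,3-dioxolan-4-yl]methanone | O=C(c1ccc(OCc2ccccc2)c(OCc2ccccc2)c1)[C@H]1COC(C)(C)O1
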